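The synthesis rests on opening the butenolide (the ring made of O, C16, C17, C18 and C19) at two bonds, C17–CH3 and C19–O. In this ring the methyl branch lies on C17, the carbon β to the carbonyl C19, and the alkyl oxygen lies on C16; that is the arrangement produced when a methyl cuprate adds syn across a 4-hydroxy-2-ynoate, because ester and carbinol then stand cis and lactonise in the same operation. The precursor is a methyl 4-hydroxynon-6-en-2-ynoate that already carries the 13E olefin, the silyl-protected C13 hydroxymethyl group and the (5S,10S) decalin taken from (+)-sclareolide; its C16 epimers are later merged in the Z-ylidene.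

Key step: step 7

Remarks on the chemistry
- Numbering: decalin C1–C10 (ring fusion C5/C10, olefin C8=C9), tether C11–C12, olefin C13=C14 (C13 bears the CH2O group), C15, lactone carbons C16–C19 (C19 is the carbonyl).
- Dec = (4aS,8aS)-2,5,5,8a-tetramethyl-3,4,4a,5,6,7,8,8a-octahydronaphthalen-1-yl; TBS = tert-butyldimethylsilyl; TIPS = triisopropylsilyl.
- Assumption: compounds 14 to 17 are carried as the mixture of C16 epimers, since C16 becomes sp2 in step 8 and again in step 9.
- The precursor 14 and the product 17 of the key step were checked against the target: the olefin geometry at C13=C14 (CH2O trans to C15) and the decalin configuration agree, so no structure was changed.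

Step 1
Reactants: 1 (+)-sclareolide
Product: 2 methyl 2-Dec-acetate
Conditions: conc. H2SO4, MeOH, 50 °C
Reagents that add atoms: methanol, CO
Why: Acid-mediated opening of the tertiary lactone by alkyl–oxygen ionisation (E1) with Fischer esterification should give the thermodynamically preferred tetrasubstituted C8=C9 olefin without touching C5 and C10; minor olefin isomers would be removed on AgNO3-doped silica.

Step 2
Reactants: 2 methyl 2-Dec-acetate
Product: 3 2-Dec-ethan-1-ol
Conditions: LiAlH4, THF, 0 °C → rt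
Reagents that add atoms: none
Why: Hydride reduction of an ester to the primary alcohol; the isolated tetrasubstituted olefin is inert and no stereocentre is involved.

Step 3
Reactants: 3 2-Dec-ethan-1-ol
Product: 4 1-bromo-2-Dec-ethane
Conditions: CBr4, PPh3, CH2Cl2, 0 °C
Reagents that add atoms: carbon tetrabromide, BrC(Br)(Br)Br
Why: Appel bromination of a primary alcohol under neutral conditions, which avoids acid that could move the C8=C9 olefin.

Step 4
Reactants: 4 1-bromo-2-Dec-ethane; 5 tert-butyldimethyl(prop-2-yn-1-yloxy)silane; 6 ethylene oxide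
Product: 10 (3E)-4-{[(tert-butyldimethylsilyl)oxy]methyl}-6-Dec-hex-3-en-1-ol, via Grignard reagent 7 (not isolated), via alkylcopper 8 (not isolated), via alkenylcopper 9 (not isolated)
Conditions: Mg, THF, 40 °C; CuBr·SMe2, THF/Me2S, −45 °C; 5, −25 °C; LiC≡C(CH2)2CH3 (from 1-pentyne, n-BuLi), HMPA, then 6 (solution in THF), −78 → −20 °C; aq NH4Cl
Reagents that add atoms: none
Why: Normant carbocupration, in which the alkylcopper adds syn across the terminal alkyne with the alkyl group on the internal carbon C13 and copper on C14 (the bulky, poorly coordinating silyl ether in THF should prevent oxygen-directed reversal), and the configurationally stable alkenylcopper, activated as a mixed alkynyl cuprate, opens ethylene oxide with retention so that C12 and C15 end up cis (13E).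

Step 5
Reactants: 10 (3E)-4-{[(tert-butyldimethylsilyl)oxy]methyl}-6-Dec-hex-3-en-1-ol
Product: 11 (3E)-4-{[(tert-butyldimethylsilyl)oxy]methyl}-6-Dec-hex-3-enal
Conditions: Dess–Martin periodinane, NaHCO3, CH2Cl2, 0 °C; used crude at once
Reagents that add atoms: none
Why: Dess–Martin oxidation of a primary alcohol under buffered, non-basic conditions, chosen so that the β,γ-olefin C13=C14 does not move into conjugation with the aldehyde.

Step 6
Reactants: 11 (3E)-4-{[(tert-butyldimethylsilyl)oxy]methyl}-6-Dec-hex-3-enal; 12 methyl propiolate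
Product: 14 methyl (6E)-7-{[(tert-butyldimethylsilyl)oxy]methyl}-4-hydroxy-9-Dec-non-6-en-2-ynoate (both C16 epimers), via lithiated methyl propiolate 13 (not isolated)
Conditions: 12, LiN(SiMe3)2, THF, −78 °C; then 11, −78 °C; AcOH, −78 °C
Reagents that add atoms: none
Why: 1,2-Addition of a lithium acetylide (lithiated methyl propiolate, kept at −78 °C) to an aldehyde; the C16 carbinol forms without control as both epimers, which is harmless because C16 becomes sp2 later.

Step 7
Reactants: 14 methyl (6E)-7-{[(tert-butyldimethylsilyl)oxy]methyl}-4-hydroxy-9-Dec-non-6-en-2-ynoate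
Product: 17 5-[(2E)-3-{[(tert-butyldimethylsilyl)oxy]methyl}-5-Dec-pent-2-en-1-yl]-4-methylfuran-2(5H)-one (both C16 epimers), via alkenylcopper syn-adduct 15 (not isolated), via Z-hydroxy enoate 16 (not isolated)
Conditions: Me2CuLi (3 equiv, from CuI and MeLi), THF, −78 °C; aq NH4Cl, −78 °C → rt
Reagents that add atoms: lithium dimethylcuprate (Me2CuLi), [Li+].C[Cu-]C
Why: The cuprate forms a π-complex with the electron-poor alkyne and carbometalates it syn, the methyl group going to C17 (the β-carbon, as fixed by polarisation through the ester) and copper to C18, so that the ester and the C16 oxygen stand cis. The closest known reaction type is the conjugate addition of lithium dialkylcuprates to γ-hydroxy-α,β-acetylenic esters, which gives β-substituted butenolides on work-up. The ring closes by 5-exo-trig acyl substitution of the C16 oxygen on the ester carbonyl C19 with loss of methanol. No stereocentre is created, and C16 stays as the epimer mixture. The step needs syn selectivity, which is secured by addition and protonation at −78 °C before the α-cuprio ester can equilibrate through its allenolate, and it needs excess cuprate because the free hydroxyl consumes one methyl group as methane. The silyl ether and the two isolated olefins are inert to the cuprate.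

Step 8
Reactants: 17 5-[(2E)-3-{[(tert-butyldimethylsilyl)oxy]methyl}-5-Dec-pent-2-en-1-yl]-4-methylfuran-2(5H)-one
Product: 18 2-[(2E)-3-{[(tert-butyldimethylsilyl)oxy]methyl}-5-Dec-pent-2-en-1-yl]-3-methyl-5-[(triisopropylsilyl)oxy]furan
Conditions: TIPSOTf, Et3N, CH2Cl2, 0 °C; non-aqueous work-up (pentane)
Reagents that add atoms: triisopropylsilyl trifluoromethanesulfonate, CC(C)[Si](OS(=O)(=O)C(F)(F)F)(C(C)C)C(C)C
Why: Soft enolisation of a butenolide with a silyl triflate and triethylamine removes the γ-hydrogen on C16 and gives the aromatic 2-silyloxyfuran, the usual way to activate the γ-position; the C16 stereocentre disappears here.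

Step 9
Reactants: 18 2-[(2E)-3-{[(tert-butyldimethylsilyl)oxy]methyl}-5-Dec-pent-2-en-1-yl]-3-methyl-5-[(triisopropylsilyl)oxy]furan
Product: 20 (5Z)-5-[(2E)-3-{[(tert-butyldimethylsilyl)oxy]methyl}-5-Dec-pent-2-en-1-ylidene]-4-methylfuran-2(5H)-one, via γ-bromobutenolide 19 (not isolated)
Conditions: NBS, THF, −78 °C; then Et3N, −78 → 0 °C
Reagents that add atoms: none
Why: Electrophilic γ-bromination of the silyl dienolate (far more nucleophilic than the isolated olefins at −78 °C) followed by amine-induced dehydrobromination of the tertiary γ-bromo lactone, the elimination known from 3-bromo-3-alkylphthalides; the Z geometry at C15=C16 should prevail because the E isomer would press C14 against the C17 methyl group (allylic 1,3-strain).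

Step 10
Reactants: 20 (5Z)-5-[(2E)-3-{[(tert-butyldimethylsilyl)oxy]methyl}-5-Dec-pent-2-en-1-ylidene]-4-methylfuran-2(5H)-one
Product: 21 (5Z)-5-[(2E)-3-(hydroxymethyl)-5-Dec-pent-2-en-1-ylidene]-4-methylfuran-2(5H)-one (target)
Conditions: HF·pyridine, pyridine, THF, 0 °C → rt
Reagents that add atoms: none
Why: Fluoride-mediated cleavage of a primary allylic silyl ether with pyridine-buffered HF·pyridine, mild enough to leave the Z-ylidene butenolide and both olefin geometries untouched.

Compound list
1 | (+)-sclareolide, (3aR,5aS,9aS,9bR)-3a,6,6,9a-tetramethyldecahydronaphtho[2,1-b]furan-2(1H)-one | O=C1C[C@H]2[C@@](C)(CC[C@H]3C(C)(C)CCC[C@]23C)O1 | starting material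
2 | methyl 2-[(4aS,8aS)-2,5,5,8a-tetramethyl-3,4,4a,5,6,7,8,8a-octahydronaphthalen-1-yl]acetate (methyl 2-Dec-acetate) | COC(=O)CC1=C(C)CC[C@H]2C(C)(C)CCC[C@]12C | intermediate
3 | 2-[(4aS,8aS)-2,5,5,8a-tetramethyl-3,4,4a,5,6,7,8,8a-octahydronaphthalen-1-yl]ethan-1-ol (2-Dec-ethan-1-ol) | OCCC1=C(C)CC[C@H]2C(C)(C)CCC[C@]12C | intermediate
4 | 1-bromo-2-Dec-ethane | BrCCC1=C(C)CC[C@H]2C(C)(C)CCC[C@]12C | intermediate
5 | tert-butyldimethyl(prop-2-yn-1-yloxy)silane | C#CCO[Si](C)(C)C(C)(C)C | starting material
6 | ethylene oxide (oxirane) | C1CO1 | starting material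
7 | (2-Dec-ethyl)magnesium bromide | Br[Mg]CCC1=C(C)CC[C@H]2C(C)(C)CCC[C@]12C | intermediate
8 | (2-Dec-ethyl)copper (as its MgBr2·SMe2 complex) | [Cu]CCC1=C(C)CC[C@H]2C(C)(C)CCC[C@]12C | intermediate
9 | [(1E)-2-{[(tert-butyldimethylsilyl)oxy]methyl}-4-Dec-but-1-en-1-yl]copper (copper cis to the Dec-ethyl chain) | [Cu]/C=C(/CO[Si](C)(C)C(C)(C)C)CCC1=C(C)CC[C@H]2C(C)(C)CCC[C@]12C | intermediate
10 | (3E)-4-{[(tert-butyldimethylsilyl)oxy]methyl}-6-Dec-hex-3-en-1-ol | OCC/C=C(/CO[Si](C)(C)C(C)(C)C)CCC1=C(C)CC[C@H]2C(C)(C)CCC[C@]12C | intermediate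
11 | (3E)-4-{[(tert-butyldimethylsilyl)oxy]methyl}-6-Dec-hex-3-enal | O=CC/C=C(/CO[Si](C)(C)C(C)(C)C)CCC1=C(C)CC[C@H]2C(C)(C)CCC[C@]12C | intermediate
12 | methyl propiolate (methyl prop-2-ynoate) | C#CC(=O)OC | starting material
13 | methyl 3-lithioprop-2-ynoate | [Li]C#CC(=O)OC | intermediate
14 | methyl (6E)-7-{[(tert-butyldimethylsilyl)oxy]methyl}-4-hydroxy-9-Dec-non-6-en-2-ynoate (both C16 epimers) | COC(=O)C#CC(O)C/C=C(/CO[Si](C)(C)C(C)(C)C)CCC1=C(C)CC[C@H]2C(C)(C)CCC[C@]12C | intermediate
15 | methyl (6E)-7-{[(tert-butyldimethylsilyl)oxy]methyl}-2-cuprio-4-(lithiooxy)-3-methyl-9-Dec-nona-2,6-dienoate, methyl and copper cis on C17=C18 | COC(=O)/C([Cu])=C(/C)C(O[Li])C/C=C(/CO[Si](C)(C)C(C)(C)C)CCC1=C(C)CC[C@H]2C(C)(C)CCC[C@]12C | intermediate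
16 | methyl (2Z,6E)-7-{[(tert-butyldimethylsilyl)oxy]methyl}-4-hydroxy-3-methyl-9-Dec-nona-2,6-dienoate | COC(=O)/C=C(/C)C(O)C/C=C(/CO[Si](C)(C)C(C)(C)C)CCC1=C(C)CC[C@H]2C(C)(C)CCC[C@]12C | intermediate
17 | 5-[(2E)-3-{[(tert-butyldimethylsilyl)oxy]methyl}-5-Dec-pent-2-en-1-yl]-4-methylfuran-2(5H)-one (both C16 epimers) | CC1=CC(=O)OC1C/C=C(/CO[Si](C)(C)C(C)(C)C)CCC1=C(C)CC[C@H]2C(C)(C)CCC[C@]12C | intermediate
18 | 2-[(2E)-3-{[(tert-butyldimethylsilyl)oxy]methyl}-5-Dec-pent-2-en-1-yl]-3-methyl-5-[(triisopropylsilyl)oxy]furan | CC1=C(C/C=C(/CO[Si](C)(C)C(C)(C)C)CCC2=C(C)CC[C@H]3C(C)(C)CCC[C@]23C)OC(O[Si](C(C)C)(C(C)C)C(C)C)=C1 | intermediate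
19 | 5-bromo-5-[(2E)-3-{[(tert-butyldimethylsilyl)oxy]methyl}-5-Dec-pent-2-en-1-yl]-4-methylfuran-2(5H)-one | CC1=CC(=O)OC1(Br)C/C=C(/CO[Si](C)(C)C(C)(C)C)CCC1=C(C)CC[C@H]2C(C)(C)CCC[C@]12C | intermediate
20 | (5Z)-5-[(2E)-3-{[(tert-butyldimethylsilyl)oxy]methyl}-5-Dec-pent-2-en-1-ylidene]-4-methylfuran-2(5H)-one | CC1=CC(=O)O/C1=C\C=C(\CO[Si](C)(C)C(C)(C)C)CCC1=C(C)CC[C@H]2C(C)(C)CCC[C@]12C | intermediate
21 | (5Z)-5-[(2E)-3-(hydroxymethyl)-5-Dec-pent-2-en-1-ylidene]-4-methylfuran-2(5H)-one | CC1=CC(=O)O/C1=C\C=C(\CO)CCC1=C(C)CC[C@H]2C(C)(C)CCC[C@]12C | target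

Total step count: 10 steps.
Longest linear sequence: 10 steps (1 → 21); 5, 6 and 12 enter as purchased building blocks.

Steps most likely to fail

Step 4. What may go wrong: oxygen-assisted delivery of copper to the internal alkyne carbon followed by β-elimination to an allene, or sluggish opening of ethylene oxide by the alkenylcopper. The fallback sets out from 4 and comes back at 10. The Grignard reagent 7 made from 4 would be added, with CuI (10 mol %) in THF/Et2O at rt, to 5-[(4-methoxybenzyl)oxy]pent-2-yn-1-ol F1 (made from 1-[(but-3-yn-1-yloxy)methyl]-4-methoxybenzene, n-BuLi and paraformaldehyde, and first deprotonated with EtMgBr). This copper-catalysed, alkoxide-directed anti-carbomagnesiation places C12 on C13 and magnesium on C14 inside a five-membered chelate. Protonation should give (2E)-5-[(4-methoxybenzyl)oxy]-2-(2-Dec-ethyl)pent-2-en-1-ol F2 with the required geometry. Silylation (TBSCl, imidazole, DMF) would give tert-butyl{[(2E)-5-[(4-methoxybenzyl)oxy]-2-(2-Dec-ethyl)pent-2-en-1-yl]oxy}dimethylsilane F3, and DDQ (CH2Cl2/pH 7 buffer, 0 °C) would remove the 4-methoxybenzyl group to return alcohol 10.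

Step 9. What may go wrong: bromination at C18 or at the tetrasubstituted C8=C9 olefin instead of C16, or an E/Z mixture at C15=C16 that does not converge. The fallback sets out from 18 and comes back at 20. γ-Selenenylation with PhSeCl (CH2Cl2, −78 °C) would give 5-[(2E)-3-{[(tert-butyldimethylsilyl)oxy]methyl}-5-Dec-pent-2-en-1-yl]-4-methyl-5-(phenylselanyl)furan-2(5H)-one F5. Oxidation with mCPBA at −78 °C would give the corresponding selenoxide F6, which on warming with i-Pr2NH should undergo syn-elimination toward C15, the only β-carbon that carries hydrogen. Any E isomer would be equilibrated to the Z isomer with a trace of iodine in daylight.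

Step 7. What may go wrong: loss of the syn relationship through equilibration of the α-cuprio ester via its allenolate, after which the E hydroxy ester cannot lactonise, or incomplete addition. The fallback sets out from 11 and comes back at 17. Aldehyde 11 would undergo Nozaki–Hiyama–Kishi coupling with methyl (2Z)-3-iodobut-2-enoate F4 (from methyl but-2-ynoate, NaI, AcOH) using CrCl2 and catalytic NiCl2 in DMF at rt. The alkenylchromium should add to C16 with retention of the Z geometry, and the alkoxide, held cis to the ester, should lactonise to 17. In this variant the methyl group comes with the reagent and the C16–C17 bond is formed instead.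

Further compounds
F1 | step 4 | 5-[(4-methoxybenzyl)oxy]pent-2-yn-1-ol | OCC#CCCOCc1ccc(OC)cc1
F2 | step 4 | (2E)-5-[(4-methoxybenzyl)oxy]-2-(2-Dec-ethyl)pent-2-en-1-ol | OC/C(CCC1=C(C)CC[C@H]2C(C)(C)CCC[C@]12C)=C/CCOCc1ccc(OC)cc1
F3 | step 4 | tert-butyl{[(2E)-5-[(4-methoxybenzyl)oxy]-2-(2-Dec-ethyl)pent-2-en-1-yl]oxy}dimethylsilane | CC(C)(C)[Si](C)(C)OC/C(CCC1=C(C)CC[C@H]2C(C)(C)CCC[C@]12C)=C/CCOCc1ccc(OC)cc1
F4 | step 7 | methyl (2Z)-3-iodobut-2-enoate | COC(=O)/C=C(\I)C
F5 | step 9 | 5-[(2E)-3-{[(tert-butyldimethylsilyl)oxy]methyl}-5-Dec-pent-2-en-1-yl]-4-methyl-5-(phenylselanyl)furan-2(5H)-one | CC1=CC(=O)OC1([Se]c1ccccc1)C/C=C(/CO[Si](C)(C)C(C)(C)C)CCC1=C(C)CC[C@H]2C(C)(C)CCC[C@]12C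
F6 | step 9 | 5-[(2E)-3-{[(tert-butyldimethylsilyl)oxy]methyl}-5-Dec-pent-2-en-1-yl]-4-methyl-5-(phenylseleninyl)furan-2(5H)-one | CC1=CC(=O)OC1([Se](=O)c1ccccc1)C/C=C(/CO[Si](C)(C)C(C)(C)C)CCC1=C(C)CC[C@H]2C(C)(C)CCC[C@]12C
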